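**Plan**
- Retrosynthetic cuts, last bond first: the lactone acyl–oxygen bond (C15–O–C16), C14–C15 (methylenation), the O9–C13 ether bond (hydroxy-epoxide closure), the 6-oxo/7-hydroxy pair back to a C7 ketone and then to the 8,9-alkene, C11–C12 (allylic alkylation), C8–CH3, then C9–C10 and C4–C5 together, and finally the geranyl–acetoacetate bond.
- Enabling feature: rings A and B (C1–C10), with the C4 gem-dimethyl group, the quaternary C10 methyl and the adjacent functional carbons C8 and C9, carry the carbon pattern of a geranyl chain that ends in a β-keto ester (C8 = ketone, C9 = α-carbon, C11 = ester carbon).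
- Forward order: the chain is joined, rings A and B close in one cascade, C8 is methylated, and the C12–C14/C16 unit is attached at C11. The side-chain epoxide is then set, ring B is oxidised (7-ketone, 8α,9α-epoxide, 9α-OH), the tetrahydrofuran closes at C13, C15 is added, the ketone is transposed to 6-oxo-7β-OH, and the lactone closes last.
- Stereochemistry: C5 and C10 come from catalyst-controlled protonation and chair–chair folding. C9 and C8 come from α-face nucleophilic epoxidation and axial protonation of a samarium enolate. C13 comes from Sharpless epoxidation followed by invertive ring closure. C7 comes from α-face hydroboration of a Δ6 silyl enol ether.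

Key step: step 2

Remark: labdane numbering is used (C1–C10 decalin, C11–C16 side chain, C17 on C8, C20 on C10); α is the face opposite the C10 methyl; TBS = tert-butyldimethylsilyl. In the 15-nor intermediates, C14 is the former =CH2 carbon of methallyl alcohol and C16 its CH2O carbon.
Assumption: the (R)-configured chiral acid is taken to give the 5S,10S series, as it gives the normal series with homofarnesyl substrates; if the sense proves opposite, the (S)-ligand is used.

**Route**

Step 1
Reactants: 1 ethyl acetoacetate; 2 geranyl bromide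
Product: 4 ethyl (6E)-7,11-dimethyl-3-oxododeca-6,10-dienoate (ethyl geranylacetoacetate), via acetoacetate dianion 3 (not isolated)
Conditions: NaH, THF, 0 °C; n-BuLi, 0 °C; then 2, 0 °C → rt; aq. NH4Cl
Reagents that add atoms: none
Why: γ-Alkylation of the acetoacetate dianion, in which the more basic terminal carbanion displaces the primary allylic bromide by SN2 without allylic transposition, so the E-alkene is kept.

Step 2
Reactants: 4 ethyl geranylacetoacetate
Product: 5 ethyl (1R,4aS,8aS)-5,5,8a-trimethyl-2-oxodecahydronaphthalene-1-carboxylate (8-oxo; 9β-CO2Et; 5α-H; 10β-CH3)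
Conditions: (R)-2-(2-fluorobenzyloxy)-2′-hydroxy-1,1′-binaphthyl·SnCl4 (chiral Lewis acid-assisted Brønsted acid, 2 equiv), toluene, −78 °C
Reagents that add atoms: none
Why: Proposed new method: the chiral Lewis acid-assisted Brønsted acid protonates the terminal 10,11-alkene of 4 on one enantioface to give the tertiary C4 cation (product numbering) while tin(IV) holds the β-keto ester as its chelated enol, and the cascade then forms C4–C5 and C9–C10; the closest known reactions are the SnCl4-promoted racemic bicyclization of geranylacetoacetates and the enantioselective protonative cyclization of homogeranyl arenes and alcohols with this class of chiral acid, so only the pairing of the chiral proton source with the keto ester terminator is untested. Ring A closes by 6-endo-trig attack of the 6E-alkene on the C4 cation, and ring B by 6-endo-trig attack of the enol carbon C9 on the resulting C10 cation, the enol oxygen becoming the C8 ketone. C5 and C10 are set relative to each other by chair–chair, antiperiplanar addition across the E-alkene (trans fusion, 5α-H, 10β-CH3) and in the absolute sense by the catalyst-controlled face of protonation. C9 is epimerizable and should settle with the ester equatorial (9β). The step needs enantioface selection at an unfunctionalized trisubstituted alkene and C- rather than O-termination: the first rests on the chiral pocket of the acid outrunning achiral proton sources at −78 °C, the second on tin chelation, which makes C9 the nucleophilic atom.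

Step 3
Reactants: 5 bicyclic β-keto ester
Product: 7 ethyl (4aS,8aS)-5,5,8a-trimethyl-2-(trifluoromethylsulfonyloxy)-3,4,4a,5,6,7,8,8a-octahydronaphthalene-1-carboxylate (Δ8 enol triflate), via sodium enolate 6 (not isolated)
Conditions: NaH, Et2O, 0 °C → rt; Tf2O, 0 °C
Reagents that add atoms: trifluoromethanesulfonic anhydride, O=S(=O)(OS(=O)(=O)C(F)(F)F)C(F)(F)F
Why: Enol triflate formation by O-sulfonylation of the sodium enolate of a cyclic β-keto ester, which can only be the C8=C9 enolate, so a single tetrasubstituted vinyl triflate should result.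

Step 4
Reactants: 7 enol triflate
Product: 8 ethyl drim-8-en-11-oate [ethyl (4aS,8aS)-2,5,5,8a-tetramethyl-3,4,4a,5,6,7,8,8a-octahydronaphthalene-1-carboxylate]
Conditions: Me2CuLi (from MeLi and CuI), Et2O–THF, −40 → 0 °C
Reagents that add atoms: lithium dimethylcuprate, [Li+].C[Cu-]C
Why: Addition–elimination of a Gilman cuprate on a β-triflyloxy enoate (vinyl triflate–cuprate coupling) replaces the triflate by the C8 methyl (C17).

Step 5
Reactants: 8 ethyl drim-8-en-11-oate
Product: 9 drim-8-en-11-ol [(4aS,8aS)-2,5,5,8a-tetramethyl-3,4,4a,5,6,7,8,8a-octahydronaphthalen-1-yl]methanol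
Conditions: DIBAL-H, CH2Cl2, −78 °C → rt; Rochelle salt
Reagents that add atoms: none
Why: DIBAL-H 1,2-reduction of the hindered conjugated ester gives the primary allylic alcohol and leaves the tetrasubstituted alkene untouched.

Step 6
Reactants: 9 drim-8-en-11-ol
Product: 10 11-bromodrim-8-ene (primary allylic bromide of 9; 5S,10S), used crude
Conditions: PBr3, pyridine (cat.), Et2O, −10 °C
Reagents that add atoms: phosphorus tribromide, BrP(Br)Br
Why: Conversion of a primary allylic alcohol into its bromide with PBr3 at low temperature, where the primary position of the leaving group disfavours allylic transposition.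

Step 7
Reactants: 10 11-bromodrim-8-ene; 11 2-methylprop-2-en-1-ol (methallyl alcohol)
Product: 13 (5S,10S)-15-norlabda-8,13(14)-dien-16-ol [2-methylidene-4-(drim-8-en-11-yl)butan-1-ol], via C,O-dilithiomethallyl alcohol 12 (not isolated)
Conditions: 11, n-BuLi (2 equiv), TMEDA, Et2O–hexane, 0 °C → rt; then 10, THF, −78 → 0 °C; aq. NH4Cl
Reagents that add atoms: none
Why: C-Alkylation of the allylic dianion of methallyl alcohol by the primary allylic bromide (SN2) forms C11–C12 and gives the 2-substituted allylic alcohol directly, the allyl nucleophile being symmetric across its termini so that it cannot give a regioisomer.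

Step 8
Reactants: 13 dienol
Product: 14 (5S,10S,13R)-13,14-epoxy-15-norlabd-8-en-16-ol (2,2-disubstituted epoxy alcohol)
Conditions: Ti(OiPr)4 (cat.), D-(−)-diisopropyl tartrate (cat.), t-BuOOH, 4 Å MS, CH2Cl2, −20 °C
Reagents that add atoms: tert-butyl hydroperoxide, CC(C)(C)OO
Why: Sharpless asymmetric epoxidation, in which only the allylic-alcohol alkene reacts (the ring alkene has no directing hydroxyl) and D-(−)-tartrate delivers oxygen to the face that gives the 13R epoxy alcohol according to the Sharpless mnemonic.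

Step 9
Reactants: 14 epoxy alcohol
Product: 15 (5S,10S,13S)-16-(TBS-oxy)-13,14-epoxy-15-norlabd-8-ene (same C13 geometry as 14; descriptor changes by CIP priority)
Conditions: TBSCl, imidazole, DMF, 0 °C → rt
Reagents that add atoms: tert-butyldimethylsilyl chloride, CC(C)(C)[Si](C)(C)Cl
Why: Silylation of the primary alcohol, which tells the two oxygenated one-carbon arms on C13 apart before the epoxide is opened.

Step 10
Reactants: 15 silyl ether
Product: 16 (5S,10S,13S)-16-(TBS-oxy)-13,14-epoxy-15-norlabd-8-en-7-one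
Conditions: CrO3, 3,5-dimethylpyrazole, CH2Cl2, −20 °C
Reagents that add atoms: chromium trioxide, O=[Cr](=O)=O
Why: Cr(VI) allylic oxidation of the tetrasubstituted alkene at its ring methylene C7, the position normally oxidised in drim-8-enes and labd-8-enes, gives the conjugated enone.

Step 11
Reactants: 16 enone
Product: 17 (5S,10S,13S)-16-(TBS-oxy)-8α,9α:13,14-diepoxy-15-norlabdan-7-one
Conditions: 30% H2O2, aq. NaOH, MeOH–THF, 0 °C → rt
Reagents that add atoms: hydrogen peroxide, OO
Why: Weitz–Scheffer nucleophilic epoxidation, in which hydroperoxide should add to C9 axially from the α face, anti to the axial C10 methyl, and close to the 8α,9α-epoxide (setting C9 with C11 β), while the side-chain epoxide and silyl ether are inert to alkaline peroxide.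

Step 12
Reactants: 17 epoxy ketone
Product: 18 (5S,10S,13S)-16-(TBS-oxy)-13,14-epoxy-9α-hydroxy-15-norlabdan-7-one (8α-CH3, 8β-H)
Conditions: SmI2, THF–MeOH, −90 °C; pH 7 buffer
Reagents that add atoms: none
Why: SmI2 reduction of an α,β-epoxy ketone cleaves the Cα–O bond (C8–O) and keeps the 9α-oxygen, and the samarium enolate is expected to be protonated by methanol axially from the β face, anti to the bulky 9α-oxygen, so that the C8 methyl ends equatorial (8α), which is also the more stable arrangement; isolated epoxides are not reduced under these conditions.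

Step 13
Reactants: 18 β-hydroxy ketone
Product: 19 (5S,10S,13R)-16-(TBS-oxy)-9α,13-epoxy-14-hydroxy-15-norlabdan-7-one (spiro-tetrahydrofuran)
Conditions: camphorsulfonic acid (cat.), CH2Cl2, 0 °C
Reagents that add atoms: none
Why: Acid-catalysed 5-exo-tet hydroxy-epoxide cyclisation, in which the γ-disposed tertiary C9 hydroxyl opens the 2,2-disubstituted epoxide at its more substituted carbon with inversion, as in polyether tetrahydrofuran syntheses, setting C13 and freeing the C14 hydroxyl.

Step 14
Reactants: 19 hydroxy ether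
Product: 20 (5S,10S,13S)-16-(TBS-oxy)-9α,13-epoxy-7-oxo-15-norlabdan-14-al
Conditions: Dess–Martin periodinane, NaHCO3, CH2Cl2, 0 °C → rt
Reagents that add atoms: none
Why: Dess–Martin oxidation of the primary neopentyl alcohol gives a non-enolisable α-alkoxy aldehyde under buffered, non-basic conditions that leave the β-alkoxy ketone alone.

Step 15
Reactants: 20 keto aldehyde
Product: 21 (5S,10S,13R)-16-(TBS-oxy)-9α,13-epoxylabd-14-en-7-one
Conditions: Ph3P=CH2 (from Ph3PCH3Br and KHMDS, 1.2 equiv), THF, −78 → 0 °C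
Reagents that add atoms: methylenetriphenylphosphorane, C=P(c1ccccc1)(c1ccccc1)c1ccccc1
Why: Wittig methylenation, in which the aldehyde should react far faster than the hindered C7 ketone at low temperature, supplies C15 as a vinyl carbon.

Step 16
Reactants: 21 vinyl ketone
Product: 23 (5S,10S,13R)-7,16-bis(TBS-oxy)-9α,13-epoxylabda-6,14-diene (Δ6 silyl enol ether), via lithium Δ6-enolate 22 (not isolated)
Conditions: LDA, THF, −78 °C; TBSCl, HMPA, −78 → 0 °C
Reagents that add atoms: tert-butyldimethylsilyl chloride, CC(C)(C)[Si](C)(C)Cl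
Why: Kinetic deprotonation by LDA at the methylene C6 rather than at the tertiary C8–H, followed by O-silylation, gives the Δ6 silyl enol ether and, by not forming the C8 enolate, avoids both C8 epimerisation and β-elimination of the C9 ether oxygen.

Step 17
Reactants: 23 silyl enol ether
Product: 25 (5S,10S,13R)-7β,16-bis(TBS-oxy)-9α,13-epoxylabdane-6α,15-diol, via 6α,15-bis(borane) adduct 24 (not isolated)
Conditions: BH3·THF (excess), THF, 0 °C → rt; NaBO3·4H2O, H2O, rt
Reagents that add atoms: sodium perborate, [Na+].[Na+].O[B-]1(O)OO[B-](O)(O)OO1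
Why: Hydroboration–oxidation, in which boron adds to C6 (β to the silyloxy group) from the α face because the β face of C6 is screened by the syn-axial C4β and C10 methyls, so that hydrogen reaches C7 from the α face and the silyloxy group becomes 7β (equatorial), while the vinyl group is hydroborated anti-Markovnikov in the same operation and buffered perborate oxidation avoids silyl migration.

Step 18
Reactants: 25 diol
Product: 26 (5S,10S,13R)-7β,16-bis(TBS-oxy)-9α,13-epoxy-6-oxolabdan-15-al
Conditions: Dess–Martin periodinane (excess), NaHCO3, CH2Cl2, rt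
Reagents that add atoms: none
Why: Dess–Martin oxidation of both hydroxyls gives the C6 ketone and the C15 aldehyde under buffered conditions that should not epimerise C5 or C7.

Step 19
Reactants: 26 keto aldehyde
Product: 27 (5S,10S,13R)-7β,16-bis(TBS-oxy)-9α,13-epoxy-6-oxolabdan-15-oic acid
Conditions: NaClO2, NaH2PO4, 2-methyl-2-butene, t-BuOH–H2O, rt
Reagents that add atoms: sodium chlorite, [Na+].[O-]Cl=O
Why: Pinnick oxidation converts the aldehyde into the carboxylic acid under mildly acidic conditions that spare the silyl ethers, the ketone and the β-alkoxy carbonyl array.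

Step 20
Reactants: 27 keto acid
Product: 29 (5S,7R,8R,9R,10S,13R)-7β-hydroxy-6-oxo-9α,13-epoxylabdan-15,16-olide (CNP0291402.1), via dihydroxy acid 28 (not isolated)
Conditions: 48% aq. HF, MeCN, 0 °C → rt
Reagents that add atoms: none
Why: Acidic fluoride desilylation frees the C7 and C16 hydroxyls and the γ-hydroxy acid should lactonise spontaneously (favoured by the quaternary C13), all without base, so that retro-oxa-Michael opening at C13 and ketol isomerisation are avoided.

**Compound list**
1 | ethyl acetoacetate | CCOC(=O)CC(C)=O | starting material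
2 | geranyl bromide | CC(C)=CCC/C(C)=C/CBr | starting material
3 | sodium lithium dianion of ethyl acetoacetate | C=C([O-])C=C([O-])OCC.[Na+].[Li+] | intermediate (not isolated)
4 | ethyl (6E)-7,11-dimethyl-3-oxododeca-6,10-dienoate | CCOC(=O)CC(=O)CC/C=C(\C)CCC=C(C)C | intermediate
5 | ethyl (1R,4aS,8aS)-5,5,8a-trimethyl-2-oxodecahydronaphthalene-1-carboxylate | O=C1CC[C@H]2C(C)(C)CCC[C@]2(C)[C@H]1C(=O)OCC | intermediate
6 | sodium enolate of 5 | CCOC(=O)C1=C([O-])CC[C@H]2C(C)(C)CCC[C@]12C.[Na+] | intermediate (not isolated)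
7 | Δ8 enol triflate of 5 | CCOC(=O)C1=C(OS(=O)(=O)C(F)(F)F)CC[C@H]2C(C)(C)CCC[C@]12C | intermediate
8 | ethyl drim-8-en-11-oate | CCOC(=O)C1=C(C)CC[C@H]2C(C)(C)CCC[C@]12C | intermediate
9 | drim-8-en-11-ol | OCC1=C(C)CC[C@H]2C(C)(C)CCC[C@]12C | intermediate
10 | 11-bromodrim-8-ene | BrCC1=C(C)CC[C@H]2C(C)(C)CCC[C@]12C | intermediate
11 | 2-methylprop-2-en-1-ol | CC(=C)CO | starting material
12 | C,O-dilithiomethallyl alcohol | [Li]CC(=C)CO[Li] | intermediate (not isolated)
13 | (5S,10S)-15-norlabda-8,13(14)-dien-16-ol | C=C(CO)CCC1=C(C)CC[C@H]2C(C)(C)CCC[C@]12C | intermediate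
14 | (5S,10S,13R)-13,14-epoxy-15-norlabd-8-en-16-ol | OC[C@@]1(CO1)CCC2=C(C)CC[C@H]3C(C)(C)CCC[C@]23C | intermediate
15 | (5S,10S,13S)-16-(TBS-oxy)-13,14-epoxy-15-norlabd-8-ene | CC(C)(C)[Si](C)(C)OC[C@@]1(CO1)CCC2=C(C)CC[C@H]3C(C)(C)CCC[C@]23C | intermediate
16 | (5S,10S,13S)-16-(TBS-oxy)-13,14-epoxy-15-norlabd-8-en-7-one | CC(C)(C)[Si](C)(C)OC[C@@]1(CO1)CCC2=C(C)C(=O)C[C@H]3C(C)(C)CCC[C@]23C | intermediate
17 | (5S,10S,13S)-16-(TBS-oxy)-8α,9α:13,14-diepoxy-15-norlabdan-7-one | CC(C)(C)[Si](C)(C)OC[C@@]1(CO1)CC[C@@]23O[C@]2(C)C(=O)C[C@H]4C(C)(C)CCC[C@]34C | intermediate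
18 | (5S,10S,13S)-16-(TBS-oxy)-13,14-epoxy-9α-hydroxy-8α-methyl-15-norlabdan-7-one | CC(C)(C)[Si](C)(C)OC[C@@]1(CO1)CC[C@@]2(O)[C@H](C)C(=O)C[C@H]3C(C)(C)CCC[C@]23C | intermediate
19 | (5S,10S,13R)-16-(TBS-oxy)-9α,13-epoxy-14-hydroxy-15-norlabdan-7-one | C[C@@H]1C(=O)C[C@H]2C(C)(C)CCC[C@]2(C)[C@@]12CC[C@@](CO)(CO[Si](C)(C)C(C)(C)C)O2 | intermediate
20 | (5S,10S,13S)-16-(TBS-oxy)-9α,13-epoxy-7-oxo-15-norlabdan-14-al | C[C@@H]1C(=O)C[C@H]2C(C)(C)CCC[C@]2(C)[C@@]12CC[C@@](C=O)(CO[Si](C)(C)C(C)(C)C)O2 | intermediate
21 | (5S,10S,13R)-16-(TBS-oxy)-9α,13-epoxylabd-14-en-7-one | C[C@@H]1C(=O)C[C@H]2C(C)(C)CCC[C@]2(C)[C@@]12CC[C@@](C=C)(CO[Si](C)(C)C(C)(C)C)O2 | intermediate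
22 | lithium Δ6-enolate of 21 | C[C@@H]1C([O-])=C[C@H]2C(C)(C)CCC[C@]2(C)[C@@]12CC[C@@](C=C)(CO[Si](C)(C)C(C)(C)C)O2.[Li+] | intermediate (not isolated)
23 | (5S,10S,13R)-7,16-bis(TBS-oxy)-9α,13-epoxylabda-6,14-diene | C[C@@H]1C(O[Si](C)(C)C(C)(C)C)=C[C@H]2C(C)(C)CCC[C@]2(C)[C@@]12CC[C@@](C=C)(CO[Si](C)(C)C(C)(C)C)O2 | intermediate
24 | 6α,15-bis(borane) adduct of 23 (7β-OTBS) | C[C@@H]1[C@@H](O[Si](C)(C)C(C)(C)C)[C@H](B)[C@H]2C(C)(C)CCC[C@]2(C)[C@@]12CC[C@@](CCB)(CO[Si](C)(C)C(C)(C)C)O2 | intermediate (not isolated)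
25 | (5S,10S,13R)-7β,16-bis(TBS-oxy)-9α,13-epoxylabdane-6α,15-diol | C[C@@H]1[C@@H](O[Si](C)(C)C(C)(C)C)[C@H](O)[C@H]2C(C)(C)CCC[C@]2(C)[C@@]12CC[C@@](CCO)(CO[Si](C)(C)C(C)(C)C)O2 | intermediate
26 | (5S,10S,13R)-7β,16-bis(TBS-oxy)-9α,13-epoxy-6-oxolabdan-15-al | C[C@@H]1[C@@H](O[Si](C)(C)C(C)(C)C)C(=O)[C@H]2C(C)(C)CCC[C@]2(C)[C@@]12CC[C@@](CC=O)(CO[Si](C)(C)C(C)(C)C)O2 | intermediate
27 | (5S,10S,13R)-7β,16-bis(TBS-oxy)-9α,13-epoxy-6-oxolabdan-15-oic acid | C[C@@H]1[C@@H](O[Si](C)(C)C(C)(C)C)C(=O)[C@H]2C(C)(C)CCC[C@]2(C)[C@@]12CC[C@@](CC(=O)O)(CO[Si](C)(C)C(C)(C)C)O2 | intermediate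
28 | (5S,10S,13R)-9α,13-epoxy-7β,16-dihydroxy-6-oxolabdan-15-oic acid | C[C@@H]1[C@@H](O)C(=O)[C@H]2C(C)(C)CCC[C@]2(C)[C@@]12CC[C@@](CC(=O)O)(CO)O2 | intermediate (not isolated)
29 | (5S,7R,8R,9R,10S,13R)-7β-hydroxy-6-oxo-9α,13-epoxylabdan-15,16-olide | C[C@@H]1[C@@H](O)C(=O)[C@H]2C(C)(C)CCC[C@]2(C)[C@@]12CC[C@@]1(COC(=O)C1)O2 | target

**Totals**
Total steps: 20. Longest linear sequence: 20 steps (1 and 2 to 29); methallyl alcohol 11 enters at step 7.

**Steps most likely to fail**

1. Step 2. Enantiocontrol may be lost through achiral background protonation by HCl/SnCl4 set free when the keto ester chelates tin, and oxygen may terminate the cascade in place of C9. Fallback, setting out from 4: SnCl4 in wet CH2Cl2 at 0 °C, the established Lewis-acid bicyclisation, gives the racemic trans-keto ester F1. Condensation with (S)-1-phenylethylamine (AcOH cat., toluene, water removal) turns it into two diastereomeric β-enamino esters that are separated by crystallisation or chromatography. The (4aS,8aS) enamino ester F2 is hydrolysed with aqueous HCl in THF, and the route is rejoined at 5.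

2. Step 11. Conjugate addition of hydroperoxide at the fully substituted, neopentyl C9 may be too slow, so that the enone is recovered or the ester-free side chain suffers instead. Fallback, setting out from 16: Luche reduction (NaBH4, CeCl3, MeOH, −78 °C) gives the 7β-allylic alcohol F3, and acetylation (Ac2O, pyridine, DMAP) gives the allylic acetate F4, which lacks a directing hydroxyl. Its electron-rich tetrasubstituted alkene is epoxidised electrophilically with mCPBA (NaHCO3, CH2Cl2, 0 °C) from the α face, away from the C10 methyl and the 7β-acetoxy group, to give the epoxy acetate F5. Methanolysis (K2CO3, MeOH) gives the epoxy alcohol F6, and Dess–Martin oxidation returns to 17.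

3. Step 13. Under acid the tertiary aldol may dehydrate to the conjugated enone before the ether forms. Fallback, setting out from 18: NaBH4 (MeOH, 0 °C) reduces the C7 ketone to the 7,9-diol F7 (either C7 epimer serves), which cannot dehydrate through an enol. Camphorsulfonic acid then closes the tetrahydrofuran to the ether diol F8, and Dess–Martin oxidation of both hydroxyls rejoins the route at 20.

**Further compounds**
F1 | step 2 | racemic ethyl trans-5,5,8a-trimethyl-2-oxodecahydronaphthalene-1-carboxylate (both enantiomers) | O=C1CC[C@H]2C(C)(C)CCC[C@]2(C)[C@H]1C(=O)OCC.O=C1CC[C@@H]2C(C)(C)CCC[C@@]2(C)[C@@H]1C(=O)OCC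
F2 | step 2 | ethyl (4aS,8aS)-5,5,8a-trimethyl-2-{[(1S)-1-phenylethyl]amino}-3,4,4a,5,6,7,8,8a-octahydronaphthalene-1-carboxylate | CCOC(=O)C1=C(N[C@@H](C)c2ccccc2)CC[C@H]3C(C)(C)CCC[C@]13C
F3 | step 11 | (5S,10S,13S)-16-(TBS-oxy)-13,14-epoxy-15-norlabd-8-en-7β-ol | CC(C)(C)[Si](C)(C)OC[C@@]1(CO1)CCC2=C(C)[C@@H](O)C[C@H]3C(C)(C)CCC[C@]23C
F4 | step 11 | 7β-acetate of F3 | CC(C)(C)[Si](C)(C)OC[C@@]1(CO1)CCC2=C(C)[C@@H](OC(C)=O)C[C@H]3C(C)(C)CCC[C@]23C
F5 | step 11 | (5S,10S,13S)-7β-acetoxy-16-(TBS-oxy)-8α,9α:13,14-diepoxy-15-norlabdane | CC(C)(C)[Si](C)(C)OC[C@@]1(CO1)CC[C@@]23O[C@]2(C)[C@@H](OC(C)=O)C[C@H]4C(C)(C)CCC[C@]34C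
F6 | step 11 | (5S,10S,13S)-16-(TBS-oxy)-8α,9α:13,14-diepoxy-15-norlabdan-7β-ol | CC(C)(C)[Si](C)(C)OC[C@@]1(CO1)CC[C@@]23O[C@]2(C)[C@@H](O)C[C@H]4C(C)(C)CCC[C@]34C
F7 | step 13 | (5S,10S,13S)-16-(TBS-oxy)-13,14-epoxy-8α-methyl-15-norlabdane-7β,9α-diol | CC(C)(C)[Si](C)(C)OC[C@@]1(CO1)CC[C@@]2(O)[C@H](C)[C@@H](O)C[C@H]3C(C)(C)CCC[C@]23C
F8 | step 13 | (5S,10S,13R)-16-(TBS-oxy)-9α,13-epoxy-15-norlabdane-7β,14-diol | C[C@@H]1[C@@H](O)C[C@H]2C(C)(C)CCC[C@]2(C)[C@@]12CC[C@@](CO)(CO[Si](C)(C)C(C)(C)C)O2
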